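I followed one molecule.

| flask | starting complex | incoming ligand | leaving ligand | remark | time |
|---|---|---|---|---|---|
| eta | 14 mM | 0.90 equiv | 2 equiv | run made earlier |  |
| zeta | 14 mM | 0.90 equiv | 1 equiv | run made earlier |  |
| beta | 14 mM | 0.90 equiv | 1.5 equiv | run made earlier |  |
| north | 14 mM (fed, over 3.00 min) | 0.900 equiv | 2.00 equiv | all but starting complex at the start; starting complex goes in evenly over 3.00 min, the run ends at 3.0 min | 3.0 min |
| south-east | 14 mM | 0.900 equiv | 2.00 equiv | a closed flask charged with all of it at once and left for 3.0 min | 3.0 min |
| east | 14 mM | 0.900 equiv | 2.00 equiv | a single well-mixed tank run continuously and read at steady state, 3.0 min in it on average |  |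
| west | 14 mM | 0.900 equiv (fed, over 3.00 min) | 2.00 equiv | all but incoming ligand at the start; incoming ligand goes in evenly over 3.00 min, the run ends at 3.0 min | 3.0 min |

eta run (percent of the starting complex charged)

| time / s | complex with one exchanged / % | starting complex / % |
|---|---|---|
| 10.0 | 10.0 | 90.4 |
| 15.0 | 12.3 | 86.2 |
| 30.0 | 18.4 | 78.0 |
| 50.0 | 20.9 | 74.2 |
| 60.0 | 21.8 | 72.1 |
| 80.0 | 21.1 | 70.4 |
| 120 | 19.8 | 68.2 |

zeta run (percent of the starting complex charged)

| time / min | complex with one exchanged / % | starting complex / % |
|---|---|---|
| 0.200 | 11.2 | 88.2 |
| 0.500 | 21.0 | 75.4 |
| 1.00 | 25.8 | 66.0 |
| 1.50 | 25.1 | 63.6 |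
| 2.00 | 24.0 | 60.1 |
| 3.00 | 21.4 | 57.1 |
| 4.00 | 19.7 | 54.2 |

beta run (percent of the starting complex charged)

| time / min | complex with one exchanged / % | starting complex / % |
|---|---|---|
| 0.250 | 13.1 | 86.1 |
| 0.417 | 18.0 | 80.6 |
| 0.667 | 21.5 | 74.3 |
| 1.00 | 23.3 | 69.7 |
| 1.50 | 23.1 | 65.9 |
| 2.50 | 20.3 | 63.0 |
| 4.00 | 17.8 | 59.0 |

(scatter of a reading: 0.5 percentage points)

1. the set-up with the highest amount of complex with one exchanged at the outlet or at the end, in percent of the starting complex put in ("none" if the first two lie within 2 percentage points) (north / south-east / east / west / none)
2. amount of complex with one exchanged at the outlet or at the end, in percent of the starting complex put in, north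
3. amount of complex with one exchanged at the outlet or at the end, in percent of the starting complex put in, south-east
4. amount of complex with one exchanged at the outlet or at the end, in percent of the starting complex put in, east
5. amount of complex with one exchanged at the outlet or at the end, in percent of the starting complex put in, west

- the stated concentrations are those of everything mixed, before any reaction; amounts are the same in each set-up
- the analysis behind the earlier runs scatters by 0.5 percentage points, standard deviation
- the feed brings no volume worth counting
- the earlier runs were made in a closed, stirred flask

The south-east flask has the charges of the eta run and is also closed, so I read the eta run as its first two minutes. In the first instants, starting complex (A) meets incoming ligand and becomes complex with one exchanged (B): at 10.0 s the eta run shows A at 90.4% and B at 10.0%, and the pair still sums to 100%.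

In the middle, at 60.0 s, B stands at its highest eta reading, 21.8%, higher than its neighbours. A molecule of B now faces a fork: it can return to A and stay in the pair, or leave the pair. The readings show that second exit, since the pair falls from 93.9% to 88.0% by 120 s.

I therefore defined the leak frequency λ, the points leaving the pair per minute for each point of B present, a pseudo-first-order constant. Dividing that fall by the mean B between those readings gave 0.284 min⁻¹. The zeta run, with less leaving ligand, reads 0.262 min⁻¹ from 1.00 min to 4.00 min.

Towards the end, B slides slowly, and continuing the straight line through those two eta readings, I expected 17.8% in south-east at 3.0 min.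

The forecast gave 18.5% for north, 17.5% for south-east, 16% for east and 18.5% for west, with best none, the dosed flasks ahead “since less B has had time to drain”.

The flasks gave 18.7% for north, 17.7% for south-east, 16.5% for east and 18.9% for west, so best is none: west stands 0.20 percentage points above north, less than the margin.

    starting complex + incoming ligand ⇌ leaving ligand + complex with one exchanged (K = 1.30, k = 0.994 M⁻¹ s⁻¹)
    complex with one exchanged + incoming ligand ⇌ leaving ligand + complex with two exchanged (K = 2.99, k = 0.362 M⁻¹ s⁻¹)
    starting complex + complex with one exchanged → side product (k = 0.171 M⁻¹ s⁻¹)

Carried on from the last eta reading, λ puts the south-east loss from the pair at 17.3%, and the flask shows 18.2%. West lost 10.1% to side product and complex with two exchanged, which at λ means B averaged 11.9% over the run. Of the 8.1 points west spared, A kept 6.9 points and B gained 1.2 points, and the back reaction of leaving ligand with B is the largest single effect: without it, west ends at 36.2% instead of 18.9%.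

The numbers in the tables are calculated with constants of no real substance; scatter was added.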